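Remark on the chemistry: labdane numbering is used for every cyclic compound and for the matching carbons of the acyclic precursors (C17 on C8, C18 = equatorial 4α-CH2O, C19 = axial 4β-CH3, C20 on C10, C15 = lactone carbonyl, C16 = lactone OCH2). Compounds 1, 2 and 10 are taken to be purchasable. Bn = benzyl, TBDPS = tert-butyldiphenylsilyl, TES = triethylsilyl.

## Analysis of the target

The target is a labdane-type dispiro compound. Rings A and B form a trans-decalin, C9 is the spiro atom shared by ring B and an oxolane (O–C9–C11–C12–C13), and C13 is the spiro atom shared by that oxolane and a γ-butyrolactone (C13–C14–C15(=O)–O–C16). It has seven stereocentres: C3, C4, C5, C8, C9, C10 and C13. In ring A the 3β-hydroxyl and the 4α-hydroxymethyl (C18) are equatorial, and the 4β-methyl is axial and syn to the axial C10 methyl. H5 is α, so the ring fusion is trans. On ring B the C8 methyl is α and equatorial, the C9–O bond is α and axial, and C11 is β and equatorial. C13 is R and lies too far from the decalin to be controlled by it, so it needs its own source of asymmetry. The C13 oxygen is β to the C15 carbonyl, so base can open the oxolane by β-elimination once the lactone exists. The C9 ether is tertiary and next to the quaternary C10, so strong acid invites ionisation and methyl shifts. The hardest bond is C9–O–C13, which joins two fully substituted carbons; the second difficulty is placing oxygen on only the equatorial carbon at C4. The strategy rests on rings A and B: the set C3–OH, C4 (axial CH3, equatorial CH2O), H5 and the C10 methyl is exactly the imprint of an epoxide-initiated cation–olefin bicyclisation of an (E)-configured polyene.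

## Retrosynthetic reasoning

**Target 32 back to diol 30.** The two benzyl ethers of 31 are removed last by neutral hydrogenolysis, because the finished β-alkoxy lactone tolerates neither strong base nor strong acid. The lactone C15–O16 bond of 31 is traced to diol 30, where oxidation of the unhindered C15 carbinol and capture by the C16 hydroxyl must give the lactone with C15 as carbonyl. Keeping C15 and C16 as silyl ethers until then removes every enolisable or base-labile group from the earlier steps.

**Diol 30 back to enone 25.** The C9–O bond is cut. C9 only becomes an acceptor for the hindered C13 hydroxyl when it is the β-carbon of an enone, so a C7 carbonyl is added in the retrosynthetic direction (29 from thiocarbamate 28, from alcohol 27, from ketone 26). Ketone 26 opens to the hydroxy enone 25. This disconnection is preferred to protonating a C8=C9 alkene, because a cation there would be trapped at C8 as the six-membered 8,13-ether and could rearrange. The forward conjugate addition must deliver oxygen axially to the α face of C9 and leave C8 epimerisable, so that the C17 methyl settles equatorial.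

**Enone 25 back to decalin 20.** The tetrasubstituted enone 25 comes from the exocyclic enone 24 by alkene migration, and 24 from allylic alcohol 23 and its silyl ether 22. These arise by allylic oxidation at C7 of the 8(17)-alkene 21, the benzyl ether of 20. The exocyclic alkene is used because it offers C7 as the only reactive allylic methylene.

**Decalin 20 back to polyene 19 (key disconnection).** The C4–C5 and C9–C10 bonds are cut, opening both carbocycles to the acyclic epoxy-diene 19. The terminating alkene carries a silylmethyl group on C8. The forward step must form two rings and four stereocentres (C4, C5, C9, C10) from the epoxide configuration and the alkene geometries, and must end at the 8(17)-alkene only. The allylsilane guarantees that ending, where a simple methyl-substituted alkene would give a mixture of elimination products.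

**Polyene 19 back to fragments 9 and 17.** The C9–C11 bond is cut between an sp2 and an sp3 carbon, giving vinyl iodide 9 and the alkylborane 18 made from vinyl carbinol 17. A cut at C11–C12 or C12–C13 would need either an allylic halide with silicon in the 4-position, which loses silicon by 1,4-elimination, or a carbanion β to the C13 oxygen, which eliminates. The sp2–sp3 cross-coupling avoids both and keeps the C13 chemistry separate from the polyene.

**Vinyl iodide 9 back to 1 and 2.** The benzyl ether 9 comes from epoxy alcohol 8, and 8 from allylic alcohol 7 by reagent-controlled epoxidation. The (Z)-iodo allylsilane unit of 7 is traced to the terminal alkyne of 5 by syn addition of a silylmethylcopper reagent and iodination. Alcohol 5 comes from dienyne 4 by hydroxylation of the terminal E-methyl, and 4 from geranyl bromide 1 and the C3 unit 2. The epoxide is placed after the organocopper step so that it never meets magnesium halides, and the hydroxylation is placed before it so that the allylsilane never meets the selenium oxidant.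

**Vinyl carbinol 17 back to 10.** Silyl ether 17 comes from tertiary allylic alcohol 16, and 16 from epoxide 15 by one-carbon homologation with a sulfonium ylide at the CH2 terminus; the C13–O bond is not touched. Epoxide 15 comes from epoxy alcohol 14, and 14 from the 2-substituted allylic alcohol 13 by asymmetric epoxidation, which is the only step that sets C13. Alcohol 13 arises from vinyl bromide 11 (via vinyllithium 12) and hence from 10.

## Alternatives that were turned down

**Alternative 1:** The lactone C13–C14 bond is cut, leading back to the C16 diazoacetate A1 of a preformed 9α,13-epoxide with a C13–H. In the forward step a dirhodium carboxylate or carboxamidate catalyst converts A1 to a carbenoid at C14, which inserts into the tertiary C13–H bond with retention and closes the five-membered lactone of the acetonide A2. In its favour, the C13–H bond is tertiary and activated by the ether oxygen, the five-membered insertion mode is the preferred one, and the quaternary C13 is made late with no protecting-group sequence at C15 and C16. On the lactone itself this is stronger than the chosen route, which needs a desilylation and an oxidation whose regiochemistry must be watched. Against it, A1 already contains the decalin, the C9–O spiro linkage and a defined C13–H stereocentre, so the hard problems are only moved upstream. The carbenoid can also attack the oxolane oxygen to give an oxonium ylide, or insert at C12–H, or dimerise, and the C13–H bond sits next to a spiro centre. The chosen strategy instead spends its key step on two rings and four stereocentres and fixes C13 early by asymmetric epoxidation.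

**Alternative 2:** Ring A is cut at C3–C4 and C5–C10, leading to the acyclic trienoate A3 with a C10=C1–C2=C3 diene, a C4=C5 methacrylate-type dienophile and a C6–C9 tether bearing a masked C9 ketone. Heating A3 would give the octalin A4 by intramolecular Diels–Alder reaction. In its favour, the reaction is concerted, so there is no cation to rearrange or to terminate early. The C4 ester supplies C18 in the equatorial position, and the C9 ketal would let the C9–O bond and the side chain be built by carbonyl addition. That is a stronger way to oxygenate C9 than the chosen route, which must introduce and then erase a C7 ketone. Against it, both new bonds form at fully substituted carbons from a 1,1-disubstituted diene terminus and a trisubstituted dienophile, so forcing conditions and an uncertain trans to cis fusion ratio are expected. Facial control must come from the single C8 stereocentre in a flexible tether. A4 has no oxygen at C3 and its alkene is at C1=C2, so the 3β-hydroxyl needs a transposition of uncertain regio- and stereochemistry. The chosen strategy takes C3–O, C4, C5 and C10 in absolute configuration from one epoxide and needs no such adjustment.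

**Alternative 3:** Only the C9–O bond is cut, leading to the hydroxy enone A5. Base would add the C13 alkoxide of A5 to C9 to give the spiro ketone A6, and protonation of the enolate would set C8. In its favour, axial attack anti to the C10 methyl gives the 9α ether, C8 is under thermodynamic control, and the five-membered spiro ring is the only possible regiochemical outcome. On these points it is exactly as strong as the chosen route, which uses the same bond construction in step 19. Against it as the central strategy, the step forms one bond and one ring, and it leaves open how the decalin with its 3,18-dioxygenation and the tetrasubstituted enone are assembled. It also places the least secure equilibrium of the problem, an addition joining two fully substituted carbons, at the centre of the plan. The small silyl groups next to the alkoxide in A5 can migrate more easily than the TBDPS groups used here. The chosen strategy supplies the enone in five functional-group steps from the cyclisation product and keeps a fallback that does not depend on conjugate addition.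

Key step: step 13

## Route

**Step 1**
Reactants: 1 geranyl bromide; 2 1-(trimethylsilyl)propyne
Product: 4 (5E)-6,10-dimethylundeca-5,9-dien-1-yne, via TMS-capped dienyne 3 (not isolated)
Conditions: 2, n-BuLi, THF, −78 °C; then 1, −78 °C to rt; then K2CO3, MeOH, rt
Reagents that add atoms: none
Why: Lithiation of 2 at its methyl group gives a silyl-capped propargyl anion that displaces the primary allylic bromide at the α-carbon (SN2 alkylation; silicon blocks allene formation), and methanolysis of the C(sp)–Si bond then frees the terminal alkyne; the E-alkene of 1 is not touched.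

**Step 2**
Reactants: 4 (5E)-6,10-dimethylundeca-5,9-dien-1-yne
Product: 5 (2E,6E)-2,6-dimethylundeca-2,6-dien-10-yn-1-ol
Conditions: SeO2 (cat.), t-BuOOH, salicylic acid (cat.), CH2Cl2, 0 °C to rt
Reagents that add atoms: tert-butyl hydroperoxide CC(C)(C)OO
Why: SeO2 allylic hydroxylation (ene reaction, then [2,3]-sigmatropic shift) goes to the E-methyl of the terminal trisubstituted alkene, the most accessible allylic site, as in the ω-hydroxylation of other polyprenyl chains; the E-geometry of the new allylic alcohol follows from the mechanism.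

**Step 3**
Reactants: 5 (2E,6E)-2,6-dimethylundeca-2,6-dien-10-yn-1-ol
Product: 7 (2E,6E,10Z)-11-iodo-2,6-dimethyl-10-[(trimethylsilyl)methyl]undeca-2,6,10-trien-1-ol, via alkenylcopper 6 (not isolated)
Conditions: Me3SiCH2MgCl (excess), CuI, LiI, THF–Et2O, −10 °C to rt; then I2, −60 °C
Reagents that add atoms: (trimethylsilyl)methylmagnesium chloride C[Si](C)(C)C[Mg]Cl; iodine II
Why: syn-Carbocupration of the terminal alkyne by (trimethylsilyl)methylcopper puts the silylmethyl group on the internal carbon and copper on the terminal carbon, cis to each other, and iodinolysis with retention gives the vinyl iodide in which C7 and iodine are trans, the geometry needed at C8=C9; the hydroxyl is carried as its magnesium alkoxide and no epoxide is present yet.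

**Step 4**
Reactants: 7 (2E,6E,10Z)-11-iodo-2,6-dimethyl-10-[(trimethylsilyl)methyl]undeca-2,6,10-trien-1-ol
Product: 8 (2S,3S)-epoxy alcohol of 7
Conditions: Ti(OiPr)4 (cat.), L-(+)-diethyl tartrate (cat.), t-BuOOH, 4 Å MS, CH2Cl2, −20 °C
Reagents that add atoms: tert-butyl hydroperoxide CC(C)(C)OO
Why: Sharpless asymmetric epoxidation acts only on the allylic alcohol, so the allylsilane, the vinyl iodide and the internal alkene stay; the L-(+)-tartrate complex delivers oxygen to the face that gives the (2S,3S)-epoxide (3S, 4S in labdane numbering), with the CH2O group trans to C2 as fixed by the E-alkene.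

**Step 5**
Reactants: 8 (2S,3S)-epoxy alcohol
Product: 9 (2S,3S)-epoxy benzyl ether (vinyl iodide fragment)
Conditions: NaH, BnBr, Bu4NI (cat.), THF, 0 °C to rt
Reagents that add atoms: benzyl bromide BrCc1ccccc1
Why: Williamson etherification of the primary alkoxide; the trisubstituted epoxide, the allylsilane and the vinyl iodide are inert to NaH at this temperature and no stereocentre is involved.

**Step 6**
Reactants: 10 3-bromobut-3-en-1-ol
Product: 11 TBDPS ether of 10
Conditions: TBDPSCl, imidazole, CH2Cl2, rt
Reagents that add atoms: tert-butyl(chloro)diphenylsilane CC(C)(C)[Si](Cl)(c1ccccc1)c1ccccc1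
Why: Standard silylation of a primary alcohol; the TBDPS ether (future C15–O) withstands the organolithium, Lewis acid and mild acid used later.

**Step 7**
Reactants: 11 TBDPS ether of 3-bromobut-3-en-1-ol
Product: 13 4-(TBDPS-oxy)-2-methylidenebutan-1-ol, via vinyllithium 12 (not isolated)
Conditions: t-BuLi (2 equiv), Et2O, −78 °C; then (CH2O)n, −78 °C to rt
Reagents that add atoms: formaldehyde (from paraformaldehyde) C=O
Why: Bromine–lithium exchange gives a 2-lithioalkene that cannot eliminate the remote silyloxy group, and its addition to formaldehyde gives the 2-substituted allylic alcohol (the new carbon is C16).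

**Step 8**
Reactants: 13 4-(TBDPS-oxy)-2-methylidenebutan-1-ol
Product: 14 (R)-epoxy alcohol
Conditions: Ti(OiPr)4 (cat.), D-(−)-diethyl tartrate (cat.), t-BuOOH, 4 Å MS, CH2Cl2, −20 °C
Reagents that add atoms: tert-butyl hydroperoxide CC(C)(C)OO
Why: Sharpless asymmetric epoxidation of a 1,1-disubstituted allylic alcohol; the D-(−)-tartrate complex attacks the face that gives the (R)-epoxy alcohol, which sets C13, the only stereocentre of this fragment.

**Step 9**
Reactants: 14 (R)-epoxy alcohol
Product: 15 (S)-bis-TBDPS epoxide
Conditions: TBDPSCl, imidazole, DMF, rt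
Reagents that add atoms: tert-butyl(chloro)diphenylsilane CC(C)(C)[Si](Cl)(c1ccccc1)c1ccccc1
Why: Silylation of the neopentyl-type primary alcohol (C16–O) under non-basic conditions that leave the 2,2-disubstituted epoxide closed; the descriptor changes only because the priorities change.

**Step 10**
Reactants: 15 (S)-bis-TBDPS epoxide
Product: 16 (S)-tertiary allylic alcohol
Conditions: Me3S+ I−, n-BuLi, THF, −10 °C to rt
Reagents that add atoms: trimethylsulfonium iodide C[S+](C)C.[I-]
Why: Dimethylsulfonium methylide opens the epoxide at its CH2 terminus and the resulting β-oxido sulfonium salt eliminates dimethyl sulfide, giving the one-carbon-homologated allylic alcohol (epoxide to allylic alcohol homologation); the C13–O bond is never broken, so the configuration is kept.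

**Step 11**
Reactants: 16 (S)-tertiary allylic alcohol
Product: 17 (S)-TES ether (vinyl carbinol fragment)
Conditions: Et3SiOTf, 2,6-lutidine, CH2Cl2, −78 to 0 °C
Reagents that add atoms: triethylsilyl trifluoromethanesulfonate CC[Si](CC)(CC)OS(=O)(=O)C(F)(F)F
Why: The silyl triflate caps the hindered tertiary alcohol, so the C13 oxygen cannot trap a cation in step 13; the TES group can later be removed in the presence of the TBDPS ethers.

**Step 12**
Reactants: 17 (S)-TES ether; 9 (2S,3S)-epoxy benzyl ether
Product: 19 epoxy allylsilane polyene, via alkylborane 18 (not isolated)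
Conditions: 17, 9-BBN, THF, rt; then H2O; then 9, Pd(dppf)Cl2·CH2Cl2 (cat.), AsPh3, Cs2CO3, DMF–H2O, rt
Reagents that add atoms: none
Why: Anti-Markovnikov hydroboration of the vinyl group puts boron on C11, and B-alkyl Suzuki–Miyaura coupling with the vinyl iodide forms C9–C11 with retention of alkene geometry; excess borane is quenched before 9 is added, and the epoxide, the allylsilane and the silyl ethers tolerate the mild aqueous base.

**Step 13**
Reactants: 19 epoxy allylsilane polyene
Product: 20 (13R)-18-benzyloxy-15,16-bis(TBDPS-oxy)-13-(TES-oxy)labd-8(17)-en-3β-ol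
Conditions: MeAlCl2 (2 equiv), CH2Cl2, −78 °C; then Et3N, MeOH–H2O
Reagents that add atoms: none
Why: MeAlCl2 binds the epoxide oxygen (assisted by the neighbouring benzyloxy oxygen) and weakens the C4–O bond; the C5=C10 alkene attacks C4 anti to the leaving oxygen, C9 of the allylsilane captures the developing C10 cation, and the β-silyl cation at C8 loses Me3Si+ to chloride to leave only the 8(17)-alkene. The closest known reaction type is the Lewis-acid-promoted epoxy-polyene cyclisation terminated by an allylsilane. Ring A closes 6-endo at both the alkene and the epoxide, and ring B closes 6-endo at the allylsilane alkene, each through a chair. C4 is set by inversion: the CH2OBn group, trans to C2 in the epoxide, becomes the equatorial 4α substituent and the methyl becomes axial. C5 and C10 are set by anti addition across the E-alkene in the chair, giving H5 α and the C10 methyl β (trans fusion). C9 is set by the geometry of the terminating alkene, whose C7 and C11 are trans, so C11 ends equatorial and H9 α. The absolute sense of all four comes from the (3S)-epoxide, whose oxygen stays on C3 as the equatorial 3β-hydroxyl, and C13 is a spectator. The step needs an opening that stays SN2-like, since free ionisation at C4 would allow hydride shift to a ketone and loss of the epoxide geometry; the electron-withdrawing CH2OBn group and the low temperature secure this, silicon secures the position of the alkene, and the TES cap keeps the C13 oxygen from adding to C8.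

**Step 14**
Reactants: 20 labd-8(17)-en-3β-ol
Product: 21 (13R)-3β,18-bis(benzyloxy)-15,16-bis(TBDPS-oxy)-13-(TES-oxy)labd-8(17)-ene
Conditions: NaH, BnBr, Bu4NI (cat.), THF–DMF, 0 °C to rt
Reagents that add atoms: benzyl bromide BrCc1ccccc1
Why: Williamson etherification of the equatorial secondary alcohol, so that the later oxidation and the radical deoxygenation cannot touch C3; both benzyl groups fall in the last step.

**Step 15**
Reactants: 21 bis(benzyl ether) labd-8(17)-ene
Product: 22 labd-8(17)-en-7α-ol
Conditions: SeO2 (cat.), t-BuOOH, CH2Cl2, rt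
Reagents that add atoms: tert-butyl hydroperoxide CC(C)(C)OO
Why: SeO2 allylic hydroxylation of the exocyclic alkene: selenium adds to C17, hydrogen is taken from the C7 methylene, not the hindered tertiary C9–H, and the [2,3]-shift returns the exocyclic alkene with oxygen on the axial α face of C7; this stereocentre is removed again in step 17.

**Step 16**
Reactants: 22 labd-8(17)-en-7α-ol
Product: 23 labd-8(17)-ene-7α,13-diol
Conditions: HF·pyridine, pyridine, THF, 0 °C to rt
Reagents that add atoms: none
Why: Buffered HF cleaves the TES ether much faster than the two TBDPS ethers, freeing the C13 hydroxyl before the sensitive enone is made.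

**Step 17**
Reactants: 23 labd-8(17)-ene-7α,13-diol
Product: 24 13-hydroxylabd-8(17)-en-7-one
Conditions: Dess–Martin periodinane, CH2Cl2, 0 °C to rt
Reagents that add atoms: none
Why: Dess–Martin oxidation converts the secondary allylic alcohol to the ketone and cannot oxidise the tertiary C13 alcohol.

**Step 18**
Reactants: 24 13-hydroxylabd-8(17)-en-7-one
Product: 25 13-hydroxylabd-8-en-7-one
Conditions: RhCl3·3H2O (cat.), EtOH, 75 °C
Reagents that add atoms: none
Why: Rhodium-hydride addition to the exocyclic alkene and β-hydride elimination from C9 move the double bond into conjugation inside the ring (metal-catalysed isomerisation of an α-methylene ketone to the α-methyl enone), driven by the greater stability of the tetrasubstituted conjugated enone; the C9–H stereocentre from step 13 is given up here on purpose.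

**Step 19**
Reactants: 25 13-hydroxylabd-8-en-7-one
Product: 27 9α,13-epoxylabdan-7α-ol, via spiroketone 26 (not isolated)
Conditions: t-BuOK (cat.), THF, 0 °C to rt; then NaBH4, MeOH, 0 °C
Reagents that add atoms: none
Why: Intramolecular oxa-Michael addition (5-exo-trig) of the C13 alkoxide to C9 occurs axially on the α face, anti to the C10 methyl, giving the 9α ether with C11 equatorial; the reversible conditions let C8 equilibrate through the enolate to the equatorial 8α-methyl (H8 β). Reduction in the same flask then removes the ketone that could allow retro-addition; hydride is expected from the β side because the axial C9–O bond shields the α face, and the C7 configuration is of no consequence.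

**Step 20**
Reactants: 27 9α,13-epoxylabdan-7α-ol
Product: 28 7-O-(imidazol-1-ylthiocarbonyl) derivative of 27
Conditions: 1,1'-thiocarbonyldiimidazole, DMAP (cat.), PhMe, 90 °C
Reagents that add atoms: 1,1'-thiocarbonyldiimidazole S=C(n1ccnc1)n1ccnc1
Why: Neutral thioacylation of the hindered secondary alcohol gives the radical precursor without strong base.

**Step 21**
Reactants: 28 7-O-thiocarbonylimidazolide
Product: 29 (13R)-3β,18-bis(benzyloxy)-15,16-bis(TBDPS-oxy)-9α,13-epoxylabdane
Conditions: Bu3SnH, AIBN (cat.), PhMe, 110 °C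
Reagents that add atoms: none
Why: Barton–McCombie deoxygenation: the stannyl radical adds to sulfur, the C7–O bond fragments and the secondary C7 radical takes hydrogen from the stannane; the radical is not β to the C9 oxygen, so the oxolane stays closed and C8 is not affected.

**Step 22**
Reactants: 29 9α,13-epoxylabdane bis(silyl ether)
Product: 30 (13R)-3β,18-bis(benzyloxy)-9α,13-epoxylabdane-15,16-diol
Conditions: Bu4NF, THF, rt
Reagents that add atoms: none
Why: Fluoride cleaves both TBDPS ethers; no carbonyl is present at this stage, so the basic fluoride cannot cause β-elimination.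

**Step 23**
Reactants: 30 15,16-diol
Product: 31 (13R)-3β,18-bis(benzyloxy)-9α,13-epoxylabdan-15,16-olide
Conditions: TEMPO (cat.), PhI(OAc)2, CH2Cl2, rt
Reagents that add atoms: none
Why: Oxoammonium oxidation is faster at the unhindered C15 carbinol than at the neopentyl-type C16 carbinol; the C15 aldehyde is captured by the C16 hydroxyl as a five-membered lactol, which is oxidised on to the lactone with C15 as carbonyl (oxidative lactonisation of a 1,4-diol) under nearly neutral conditions.

**Step 24**
Reactants: 31 bis(benzyl ether) lactone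
Product: 32 (13R)-3β,18-dihydroxy-9α,13-epoxylabdan-15,16-olide (target, CNP0274732.3)
Conditions: H2 (1 atm), Pd(OH)2/C, EtOAc–EtOH, rt
Reagents that add atoms: none
Why: Hydrogenolysis of both benzyl ethers under neutral conditions; the lactone and the two tertiary ether carbons are neither benzylic nor allylic and no alkene is left, so no stereocentre can be disturbed.

## Compound list

1 | geranyl bromide, (2E)-1-bromo-3,7-dimethylocta-2,6-diene | CC(C)=CCC/C(C)=C/CBr | starting material
2 | 1-(trimethylsilyl)propyne | CC#C[Si](C)(C)C | starting material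
3 | trimethyl[(5E)-6,10-dimethylundeca-5,9-dien-1-yn-1-yl]silane | CC(C)=CCC/C(C)=C/CCC#C[Si](C)(C)C | intermediate (not isolated)
4 | (5E)-6,10-dimethylundeca-5,9-dien-1-yne | CC(C)=CCC/C(C)=C/CCC#C | intermediate
5 | (2E,6E)-2,6-dimethylundeca-2,6-dien-10-yn-1-ol | OC/C(C)=C/CC/C(C)=C/CCC#C | intermediate
6 | (1Z,5E,9E)-alkenylcopper (monovalent copper) from syn-addition to 5, as its chloromagnesium alkoxide | Cl[Mg]OC/C(C)=C/CC/C(C)=C/CC/C(C[Si](C)(C)C)=C/[Cu] | intermediate (not isolated)
7 | (2E,6E,10Z)-11-iodo-2,6-dimethyl-10-[(trimethylsilyl)methyl]undeca-2,6,10-trien-1-ol | OC/C(C)=C/CC/C(C)=C/CC/C(C[Si](C)(C)C)=C/I | intermediate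
8 | {(2S,3S)-3-[(3E,7Z)-8-iodo-3-methyl-7-[(trimethylsilyl)methyl]octa-3,7-dien-1-yl]-2-methyloxiran-2-yl}methanol | OC[C@]1(C)O[C@H]1CC/C(C)=C/CC/C(C[Si](C)(C)C)=C/I | intermediate
9 | (2S,3S)-2-[(benzyloxy)methyl]-3-[(3E,7Z)-8-iodo-3-methyl-7-[(trimethylsilyl)methyl]octa-3,7-dien-1-yl]-2-methyloxirane | c1ccccc1COC[C@]1(C)O[C@H]1CC/C(C)=C/CC/C(C[Si](C)(C)C)=C/I | intermediate
10 | 3-bromobut-3-en-1-ol | OCCC(Br)=C | starting material
11 | [(3-bromobut-3-en-1-yl)oxy](tert-butyl)diphenylsilane | C=C(Br)CCO[Si](c1ccccc1)(c1ccccc1)C(C)(C)C | intermediate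
12 | {4-[(tert-butyldiphenylsilyl)oxy]but-1-en-2-yl}lithium | [Li]C(=C)CCO[Si](c1ccccc1)(c1ccccc1)C(C)(C)C | intermediate (not isolated)
13 | 4-[(tert-butyldiphenylsilyl)oxy]-2-methylidenebutan-1-ol | C=C(CO)CCO[Si](c1ccccc1)(c1ccccc1)C(C)(C)C | intermediate
14 | {(2R)-2-[2-[(tert-butyldiphenylsilyl)oxy]ethyl]oxiran-2-yl}methanol | OC[C@]1(CCO[Si](c2ccccc2)(c2ccccc2)C(C)(C)C)CO1 | intermediate
15 | (2S)-2-[2-[(tert-butyldiphenylsilyl)oxy]ethyl]-2-{[(tert-butyldiphenylsilyl)oxy]methyl}oxirane | CC(C)(C)[Si](c1ccccc1)(c1ccccc1)OC[C@]1(CCO[Si](c2ccccc2)(c2ccccc2)C(C)(C)C)CO1 | intermediate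
16 | (3S)-5-[(tert-butyldiphenylsilyl)oxy]-3-{[(tert-butyldiphenylsilyl)oxy]methyl}pent-1-en-3-ol | CC(C)(C)[Si](c1ccccc1)(c1ccccc1)OC[C@](O)(CCO[Si](c1ccccc1)(c1ccccc1)C(C)(C)C)C=C | intermediate
17 | (3S)-5-[(tert-butyldiphenylsilyl)oxy]-3-{[(tert-butyldiphenylsilyl)oxy]methyl}-3-[(triethylsilyl)oxy]pent-1-ene | CC(C)(C)[Si](c1ccccc1)(c1ccccc1)OC[C@](O[Si](CC)(CC)CC)(CCO[Si](c1ccccc1)(c1ccccc1)C(C)(C)C)C=C | intermediate
18 | B-alkyl-9-borabicyclo[3.3.1]nonane from hydroboration of 17 (boron on C11; C13 is R) | C1CCC2CCCC1B2CC[C@@](CCO[Si](c1ccccc1)(c1ccccc1)C(C)(C)C)(CO[Si](c1ccccc1)(c1ccccc1)C(C)(C)C)O[Si](CC)(CC)CC | intermediate (not isolated)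
19 | (2S,3S)-2-[(benzyloxy)methyl]-3-[(3E,7Z,11R)-13-[(tert-butyldiphenylsilyl)oxy]-11-{[(tert-butyldiphenylsilyl)oxy]methyl}-3-methyl-11-[(triethylsilyl)oxy]-7-[(trimethylsilyl)methyl]trideca-3,7-dien-1-yl]-2-methyloxirane (7Z only because the silylmethyl group outranks C7; the chain carbons C7 and C11 are trans, the farnesyl-type geometry) | c1ccccc1COC[C@]1(C)O[C@H]1CC/C(C)=C/CC/C(C[Si](C)(C)C)=C/CC[C@@](CCO[Si](c1ccccc1)(c1ccccc1)C(C)(C)C)(CO[Si](c1ccccc1)(c1ccccc1)C(C)(C)C)O[Si](CC)(CC)CC | intermediate
20 | (13R)-18-(benzyloxy)-15,16-bis[(tert-butyldiphenylsilyl)oxy]-13-[(triethylsilyl)oxy]labd-8(17)-en-3β-ol (5α-H, 9α-H, 10β-CH3, 4α-CH2OBn, 4β-CH3) | C=C1CC[C@H]2[C@](C)(COCc3ccccc3)[C@@H](O)CC[C@]2(C)[C@H]1CC[C@@](CCO[Si](c4ccccc4)(c4ccccc4)C(C)(C)C)(CO[Si](c4ccccc4)(c4ccccc4)C(C)(C)C)O[Si](CC)(CC)CC | intermediate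
21 | (13R)-3β,18-bis(benzyloxy)-15,16-bis[(tert-butyldiphenylsilyl)oxy]-13-[(triethylsilyl)oxy]labd-8(17)-ene | C=C1CC[C@H]2[C@](C)(COCc3ccccc3)[C@@H](OCc3ccccc3)CC[C@]2(C)[C@H]1CC[C@@](CCO[Si](c4ccccc4)(c4ccccc4)C(C)(C)C)(CO[Si](c4ccccc4)(c4ccccc4)C(C)(C)C)O[Si](CC)(CC)CC | intermediate
22 | (13R)-3β,18-bis(benzyloxy)-15,16-bis[(tert-butyldiphenylsilyl)oxy]-13-[(triethylsilyl)oxy]labd-8(17)-en-7α-ol | C=C1[C@H](O)C[C@H]2[C@](C)(COCc3ccccc3)[C@@H](OCc3ccccc3)CC[C@]2(C)[C@H]1CC[C@@](CCO[Si](c4ccccc4)(c4ccccc4)C(C)(C)C)(CO[Si](c4ccccc4)(c4ccccc4)C(C)(C)C)O[Si](CC)(CC)CC | intermediate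
23 | (13R)-3β,18-bis(benzyloxy)-15,16-bis[(tert-butyldiphenylsilyl)oxy]labd-8(17)-ene-7α,13-diol | C=C1[C@H](O)C[C@H]2[C@](C)(COCc3ccccc3)[C@@H](OCc3ccccc3)CC[C@]2(C)[C@H]1CC[C@@](CCO[Si](c4ccccc4)(c4ccccc4)C(C)(C)C)(CO[Si](c4ccccc4)(c4ccccc4)C(C)(C)C)O | intermediate
24 | (13R)-3β,18-bis(benzyloxy)-15,16-bis[(tert-butyldiphenylsilyl)oxy]-13-hydroxylabd-8(17)-en-7-one | C=C1C(=O)C[C@H]2[C@](C)(COCc3ccccc3)[C@@H](OCc3ccccc3)CC[C@]2(C)[C@H]1CC[C@@](CCO[Si](c4ccccc4)(c4ccccc4)C(C)(C)C)(CO[Si](c4ccccc4)(c4ccccc4)C(C)(C)C)O | intermediate
25 | (13R)-3β,18-bis(benzyloxy)-15,16-bis[(tert-butyldiphenylsilyl)oxy]-13-hydroxylabd-8-en-7-one | O=C1C[C@H]2[C@](C)(COCc3ccccc3)[C@@H](OCc3ccccc3)CC[C@]2(C)C(CC[C@@](CCO[Si](c4ccccc4)(c4ccccc4)C(C)(C)C)(CO[Si](c4ccccc4)(c4ccccc4)C(C)(C)C)O)=C1C | intermediate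
26 | (13R)-3β,18-bis(benzyloxy)-15,16-bis[(tert-butyldiphenylsilyl)oxy]-9α,13-epoxylabdan-7-one (8β-H, C17 α) | C[C@@H]1C(=O)C[C@H]2[C@](C)(COCc3ccccc3)[C@@H](OCc3ccccc3)CC[C@]2(C)[C@@]12CC[C@@](CCO[Si](c4ccccc4)(c4ccccc4)C(C)(C)C)(CO[Si](c4ccccc4)(c4ccccc4)C(C)(C)C)O2 | intermediate (not isolated)
27 | (13R)-3β,18-bis(benzyloxy)-15,16-bis[(tert-butyldiphenylsilyl)oxy]-9α,13-epoxylabdan-7α-ol (the 7-epimer would serve equally) | C[C@@H]1[C@H](O)C[C@H]2[C@](C)(COCc3ccccc3)[C@@H](OCc3ccccc3)CC[C@]2(C)[C@@]12CC[C@@](CCO[Si](c4ccccc4)(c4ccccc4)C(C)(C)C)(CO[Si](c4ccccc4)(c4ccccc4)C(C)(C)C)O2 | intermediate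
28 | O-[(13R)-3β,18-bis(benzyloxy)-15,16-bis[(tert-butyldiphenylsilyl)oxy]-9α,13-epoxylabdan-7α-yl] 1H-imidazole-1-carbothioate | C[C@@H]1[C@H](OC(=S)n3ccnc3)C[C@H]2[C@](C)(COCc3ccccc3)[C@@H](OCc3ccccc3)CC[C@]2(C)[C@@]12CC[C@@](CCO[Si](c4ccccc4)(c4ccccc4)C(C)(C)C)(CO[Si](c4ccccc4)(c4ccccc4)C(C)(C)C)O2 | intermediate
29 | (13R)-3β,18-bis(benzyloxy)-15,16-bis[(tert-butyldiphenylsilyl)oxy]-9α,13-epoxylabdane | C[C@@H]1CC[C@H]2[C@](C)(COCc3ccccc3)[C@@H](OCc3ccccc3)CC[C@]2(C)[C@@]12CC[C@@](CCO[Si](c4ccccc4)(c4ccccc4)C(C)(C)C)(CO[Si](c4ccccc4)(c4ccccc4)C(C)(C)C)O2 | intermediate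
30 | (13R)-3β,18-bis(benzyloxy)-9α,13-epoxylabdane-15,16-diol | C[C@@H]1CC[C@H]2[C@](C)(COCc3ccccc3)[C@@H](OCc3ccccc3)CC[C@]2(C)[C@@]12CC[C@@](CCO)(CO)O2 | intermediate
31 | (13R)-3β,18-bis(benzyloxy)-9α,13-epoxylabdan-15,16-olide | C[C@@H]1CC[C@H]2[C@](C)(COCc3ccccc3)[C@@H](OCc3ccccc3)CC[C@]2(C)[C@@]12CC[C@@]1(COC(=O)C1)O2 | intermediate
32 | (13R)-3β,18-dihydroxy-9α,13-epoxylabdan-15,16-olide (CNP0274732.3) | C[C@@H]1CC[C@H]2[C@](C)(CO)[C@@H](O)CC[C@]2(C)[C@@]12CC[C@@]1(COC(=O)C1)O2 | target

## Step count and uncertain steps

Total: 24 steps (steps 1–5 for the vinyl iodide fragment, steps 6–11 for the vinyl carbinol fragment, step 12 coupling, step 13 key step, steps 14–24 endgame). Longest linear sequence: 19 steps (steps 6–13, then 14–24).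

**Step 13 (key step).** The most likely failures are early termination after ring A (proton loss from the C10 cation), rearrangement of the activated epoxide to a carbonyl compound by hydride shift because the oxygenated C4 resists attack, and protodesilylation of the allylsilane by adventitious acid before cyclisation. The fallback replaces the cationic cascade by a radical one, sets out from 5 and comes back at 20. Zirconium-catalysed methylalumination of 5 (Me3Al, Cp2ZrCl2; then I2) would give (2E,6E,10E)-11-iodo-2,6,10-trimethylundeca-2,6,10-trien-1-ol F1. Asymmetric epoxidation and benzylation as in steps 4 and 5 would give the epoxy alcohol F2 and the benzyl ether F3, and coupling with 18 as in step 12 would give the methyl-terminated epoxy-diene F4. Cp2TiCl (trivalent titanium, made from Cp2TiCl2 and Mn in THF) then opens the epoxide homolytically at C4. The β-titanoxy radical closes both rings 6-endo, and the tertiary C8 radical is converted by a second equivalent of the titanium reagent to the exocyclic alkene, giving 20 after work-up. The weakness is that C4 passes through a planar radical, so its configuration depends on the chair preference and no longer on the epoxide geometry.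

**Step 19.** The addition joins two fully substituted carbons through oxygen, so the equilibrium may leave much enone; the alkoxide can also trigger migration of the neighbouring silyl group, and in that case the borohydride would reduce unreacted enone. The fallback forms C9–O by allylic substitution, sets out from 25 and comes back at 29. Reduction of 25 with NaBH4 and CeCl3·7H2O (Luche reduction) would give the allylic alcohol 13-hydroxylabd-8-en-7β-ol F5. Catalytic camphorsulfonic acid in CH2Cl2 would ionise the allylic hydroxyl, and the C13 hydroxyl would capture the allyl cation at C9 on the axial α face to give the 9α,13-epoxylabd-7-ene F6. Radical hydrogen-atom-transfer hydrogenation of the C7=C8 alkene (Mn(dpm)3, PhSiH3, t-BuOOH) would then give 29. Here C8 is set kinetically and not by equilibration, which is why this is not the main route.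

**Step 18.** The rhodium hydride may fail to migrate the double bond because the only hydrogen it can remove is the hindered tertiary C9–H, and ethanol may add to the exocyclic enone. The fallback moves the alkene before oxidising, sets out from 21 and comes back at 25. Iodine-catalysed migration of the exocyclic alkene of 21 in benzene would give the tetrasubstituted labd-8-ene F7, which must be separated from its C7=C8 isomer. Allylic oxidation at C7 with CrO3 and 3,5-dimethylpyrazole would give the 13-silyloxy enone F8, and HF·pyridine would give 25. The cost is a less clean isomerisation and possible oxidation at C11.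

**Step 3.** The silylmethylcopper reagent is less reactive than simple alkylcopper reagents, so incomplete addition is the main risk, and iodine can attack the new allylsilane if the quench is not cold and exact. The fallback introduces the silylmethyl group last by cross-coupling, sets out from 4 and comes back at 19. Bromoboration of 4 (BBr3, CH2Cl2, −78 °C; then pinacol) would give the (Z)-2-bromoalkenyl pinacol boronate F9, and iodine with NaOH would replace boron with retention to give the (Z)-2-bromo-1-iodoalkene F10. Allylic hydroxylation, asymmetric epoxidation and benzylation as in steps 2, 4 and 5 would give the allylic alcohol F11, the epoxy alcohol F12 and the benzyl ether F13. Suzuki–Miyaura coupling with 18 at the more reactive C–I bond would give the vinyl bromide polyene F14. Kumada coupling of F14 with Me3SiCH2MgCl and Pd(PPh3)4 would then give 19 with retention of geometry.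

**Step 23.** Oxidation may begin at the C16 carbinol in part, which would lead to the isomeric lactone with C16 as carbonyl. The fallback fixes the regiochemistry through protecting groups, sets out from 29 and comes back at 31. Brief treatment of 29 with HF·pyridine at 0 °C would remove the less hindered C15 silyl group first and give the 15-alcohol F15. Oxidation with TEMPO and PhI(OAc)2 in aqueous MeCN would give the 15-carboxylic acid F16. Acetic-acid-buffered Bu4NF would then free the C16 hydroxyl, which closes onto the acid to give 31.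

## Further compounds

F1 | step 13 | (2E,6E,10E)-11-iodo-2,6,10-trimethylundeca-2,6,10-trien-1-ol | OC/C(C)=C/CC/C(C)=C/CC/C(C)=C/I
F2 | step 13 | {(2S,3S)-3-[(3E,7E)-8-iodo-3,7-dimethylocta-3,7-dien-1-yl]-2-methyloxiran-2-yl}methanol | OC[C@]1(C)O[C@H]1CC/C(C)=C/CC/C(C)=C/I
F3 | step 13 | (2S,3S)-2-[(benzyloxy)methyl]-3-[(3E,7E)-8-iodo-3,7-dimethylocta-3,7-dien-1-yl]-2-methyloxirane | c1ccccc1COC[C@]1(C)O[C@H]1CC/C(C)=C/CC/C(C)=C/I
F4 | step 13 | (2S,3S)-2-[(benzyloxy)methyl]-3-[(3E,7E,11R)-13-[(tert-butyldiphenylsilyl)oxy]-11-{[(tert-butyldiphenylsilyl)oxy]methyl}-3,7-dimethyl-11-[(triethylsilyl)oxy]trideca-3,7-dien-1-yl]-2-methyloxirane | c1ccccc1COC[C@]1(C)O[C@H]1CC/C(C)=C/CC/C(C)=C/CC[C@@](CCO[Si](c1ccccc1)(c1ccccc1)C(C)(C)C)(CO[Si](c1ccccc1)(c1ccccc1)C(C)(C)C)O[Si](CC)(CC)CC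
F5 | step 19 | (13R)-3β,18-bis(benzyloxy)-15,16-bis[(tert-butyldiphenylsilyl)oxy]labd-8-ene-7β,13-diol | O[C@H]1C[C@H]2[C@](C)(COCc3ccccc3)[C@@H](OCc3ccccc3)CC[C@]2(C)C(CC[C@@](CCO[Si](c4ccccc4)(c4ccccc4)C(C)(C)C)(CO[Si](c4ccccc4)(c4ccccc4)C(C)(C)C)O)=C1C
F6 | step 19 | (13R)-3β,18-bis(benzyloxy)-15,16-bis[(tert-butyldiphenylsilyl)oxy]-9α,13-epoxylabd-7-ene | CC1=CC[C@H]2[C@](C)(COCc3ccccc3)[C@@H](OCc3ccccc3)CC[C@]2(C)[C@@]12CC[C@@](CCO[Si](c4ccccc4)(c4ccccc4)C(C)(C)C)(CO[Si](c4ccccc4)(c4ccccc4)C(C)(C)C)O2
F7 | step 18 | (13R)-3β,18-bis(benzyloxy)-15,16-bis[(tert-butyldiphenylsilyl)oxy]-13-[(triethylsilyl)oxy]labd-8-ene | C1C[C@H]2[C@](C)(COCc3ccccc3)[C@@H](OCc3ccccc3)CC[C@]2(C)C(CC[C@@](CCO[Si](c4ccccc4)(c4ccccc4)C(C)(C)C)(CO[Si](c4ccccc4)(c4ccccc4)C(C)(C)C)O[Si](CC)(CC)CC)=C1C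
F8 | step 18 | (13R)-3β,18-bis(benzyloxy)-15,16-bis[(tert-butyldiphenylsilyl)oxy]-13-[(triethylsilyl)oxy]labd-8-en-7-one | O=C1C[C@H]2[C@](C)(COCc3ccccc3)[C@@H](OCc3ccccc3)CC[C@]2(C)C(CC[C@@](CCO[Si](c4ccccc4)(c4ccccc4)C(C)(C)C)(CO[Si](c4ccccc4)(c4ccccc4)C(C)(C)C)O[Si](CC)(CC)CC)=C1C
F9 | step 3 | 2-[(1Z,5E)-2-bromo-6,10-dimethylundeca-1,5,9-trien-1-yl]-4,4,5,5-tetramethyl-1,3,2-dioxaborolane | CC(C)=CCC/C(C)=C/CC/C(Br)=C/B1OC(C)(C)C(C)(C)O1
F10 | step 3 | (1Z,5E)-2-bromo-1-iodo-6,10-dimethylundeca-1,5,9-triene | CC(C)=CCC/C(C)=C/CC/C(Br)=C/I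
F11 | step 3 | (2E,6E,10Z)-10-bromo-11-iodo-2,6-dimethylundeca-2,6,10-trien-1-ol | OC/C(C)=C/CC/C(C)=C/CC/C(Br)=C/I
F12 | step 3 | {(2S,3S)-3-[(3E,7Z)-7-bromo-8-iodo-3-methylocta-3,7-dien-1-yl]-2-methyloxiran-2-yl}methanol | OC[C@]1(C)O[C@H]1CC/C(C)=C/CC/C(Br)=C/I
F13 | step 3 | (2S,3S)-2-[(benzyloxy)methyl]-3-[(3E,7Z)-7-bromo-8-iodo-3-methylocta-3,7-dien-1-yl]-2-methyloxirane | c1ccccc1COC[C@]1(C)O[C@H]1CC/C(C)=C/CC/C(Br)=C/I
F14 | step 3 | (2S,3S)-2-[(benzyloxy)methyl]-3-[(3E,7Z,11R)-7-bromo-13-[(tert-butyldiphenylsilyl)oxy]-11-{[(tert-butyldiphenylsilyl)oxy]methyl}-3-methyl-11-[(triethylsilyl)oxy]trideca-3,7-dien-1-yl]-2-methyloxirane | c1ccccc1COC[C@]1(C)O[C@H]1CC/C(C)=C/CC/C(Br)=C/CC[C@@](CCO[Si](c1ccccc1)(c1ccccc1)C(C)(C)C)(CO[Si](c1ccccc1)(c1ccccc1)C(C)(C)C)O[Si](CC)(CC)CC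
F15 | step 23 | (13R)-3β,18-bis(benzyloxy)-16-[(tert-butyldiphenylsilyl)oxy]-9α,13-epoxylabdan-15-ol | C[C@@H]1CC[C@H]2[C@](C)(COCc3ccccc3)[C@@H](OCc3ccccc3)CC[C@]2(C)[C@@]12CC[C@@](CCO)(CO[Si](c4ccccc4)(c4ccccc4)C(C)(C)C)O2
F16 | step 23 | (13R)-3β,18-bis(benzyloxy)-16-[(tert-butyldiphenylsilyl)oxy]-9α,13-epoxylabdan-15-oic acid | C[C@@H]1CC[C@H]2[C@](C)(COCc3ccccc3)[C@@H](OCc3ccccc3)CC[C@]2(C)[C@@]12CC[C@@](CC(O)=O)(CO[Si](c4ccccc4)(c4ccccc4)C(C)(C)C)O2
A1 | alternative 1 | C16 diazoacetate of the 3,18-acetonide of (13S)-9α,13-epoxy-14,15-dinorlabdane-3β,16,18-triol (C13–H oxolane) | C[C@@H]1CC[C@H]2[C@]3(C)COC(C)(C)O[C@H]3CC[C@]2(C)[C@@]12CC[C@@H](COC(=O)C=[N+]=[N-])O2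
A2 | alternative 1 | 3,18-acetonide of the target | C[C@@H]1CC[C@H]2[C@]3(C)COC(C)(C)O[C@H]3CC[C@]2(C)[C@@]12CC[C@@]1(COC(=O)C1)O2
A3 | alternative 2 | methyl (2E,6R)-2,6-dimethyl-6-{2-[(2E)-penta-2,4-dien-2-yl]-1,3-dioxolan-2-yl}hex-2-enoate (acyclic trienoate) | C=C/C=C(\C)C1(OCCO1)[C@H](C)CC/C=C(\C)C(=O)OC
A4 | alternative 2 | trans-fused octalin with C4 methyl ester, C1=C2 alkene and C9 dioxolane | C[C@@H]1CC[C@H]2[C@](C)(C(=O)OC)CC=C[C@]2(C)C13OCCO3
A5 | alternative 3 | (13R)-15,16-bis[(tert-butyldimethylsilyl)oxy]-13-hydroxy-3β,18-(isopropylidenedioxy)labd-8-en-7-one | O=C1C[C@H]2[C@]3(C)COC(C)(C)O[C@H]3CC[C@]2(C)C(CC[C@@](CCO[Si](C)(C)C(C)(C)C)(CO[Si](C)(C)C(C)(C)C)O)=C1C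
A6 | alternative 3 | (13R)-15,16-bis[(tert-butyldimethylsilyl)oxy]-9α,13-epoxy-3β,18-(isopropylidenedioxy)labdan-7-one | C[C@@H]1C(=O)C[C@H]2[C@]3(C)COC(C)(C)O[C@H]3CC[C@]2(C)[C@@]12CC[C@@](CCO[Si](C)(C)C(C)(C)C)(CO[Si](C)(C)C(C)(C)C)O2
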